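All runs were computed from invented constants; scatter was added.

1. The closed flask dawn holds its charge for a fixed time, while the tanks noon and midnight mix fresh feed with old.

| flask | X | remark | time |
|---|---|---|---|
| birch | 0.0020 M | run made earlier |  |
| cedar | 0.0040 M | run made earlier |  |
| dawn | 0.0020 M | everything together in a closed stirred flask, run for 2.5 min | 2.5 min |
| noon | 0.0020 M | one stirred flow tank at steady state, fed with the mixture as stated, mean residence time 2.5 min |  |
| midnight | 0.0020 M | a single well-mixed tank run continuously and read at steady state, 7.50 min in it on average |  |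

birch run (percent of the X charged)

| time / min | G / % |
|---|---|
| 0.167 | 21 |
| 0.500 | 47 |
| 0.833 | 53 |
| 1.33 | 53 |
| 2.00 | 50 |
| 2.50 | 46 |

cedar run (percent of the X charged)

| time / s | G / % |
|---|---|
| 10.0 | 20 |
| 15.0 | 28 |
| 25.0 | 42 |
| 30.0 | 46 |

(readings scatter by 1.5 percentage points)

1. order of the set-ups by the amount of G at the outlet or at the end, in percent of the X put in, highest first (dawn / noon / midnight)
2. amount of G at the outlet or at the end, in percent of the X put in, dawn
3. amount of G at the outlet or at the end, in percent of the X put in, noon
4. amount of G at the outlet or at the end, in percent of the X put in, midnight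

2. At twice the charge, cedar reads 46% at 30.0 s, and birch reads 47% at the same time. That gap of 1 percentage point stands against a scatter of 1.5 points, so this pair cannot show how the rates depend on the amount. The reckoning therefore rests on birch, whose charge equals that of the three new set-ups.

3. Birch first gains 1.26 min⁻¹ of the charge per minute. Between 0.500 min and 0.833 min the gain is 0.180 min⁻¹, slower by a factor of 6.98.

4. G then falls from 53% to 46%. That gives the fade, the fraction of G lost per minute after the peak: 0.121 min⁻¹. It is a reading, with the scatter of 1.5 points on each end.

5. Run back to zero time, the fade gives a ceiling of 62.3% of the charge. The reading at 0.500 min then gives a rise constant of 3.36 min⁻¹, faster than the fade.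

6. The fade's accumulated factor in dawn is 0.739, so dawn should repeat birch's 46%. Assuming first-order steps, a tank replaces that exponential by the inverse of one plus constant times mean residence time: 0.768 for noon, which averages 2.5 min, and 0.524 for midnight. With the same treatment of the rise, noon gives 41.2% and midnight 30.3%.

7. The forecast, on grounds of “a fast split or equilibrium followed by slow loss”, gives dawn > noon > midnight: 46%, 41%, 30%.

8. The flasks give dawn > noon > midnight: 47.1%, 44.4%, 35.4%.

    L ⇌ D (K = 110, k = 0.0160 s⁻¹)
    2 X → Q (k = 6.40 M⁻¹ s⁻¹)
    X → L (k = 0.200 s⁻¹)
    L → Z (k = 0.0120 s⁻¹)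
    L ⇌ G (K = 11.0, k = 0.0490 s⁻¹)

9. In dawn, G goes from 52.6% at 1.25 min to 47.1% at 2.50 min, a fade of 0.0884 min⁻¹, slower than the one read from birch. The neighbouring flask is dawn read at 10 min. Carrying 47.1% forward at 0.121 min⁻¹ gives 19.0% there. The neighbouring flask holds 24.3% of G, the kinetic product, below the 37.9% of D.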